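The hydroazulene is cut at the ring-fusion bond C3a–C8a and at the enone bond C7–C8. This reveals a p-menthane: a 1-methylcyclohexene oxide whose neighbouring ring carbon carries the methallyl carbinol ester. The key step exploits two features of the target: the quaternary C8a flanked by carbonyl C8 and ring-fusion C3a (the mark of a pinacol-type shift), and the 6-methyl-6-ene unit of the seven-membered ring (the mark of a carbonyl-ene closure). In one flask a Lewis acid contracts the cyclohexane stereospecifically (C3a migrates from C8 to C8a) and the released aldehyde C8 is trapped by the methallyl terminus C7, closing both rings. One reagent-controlled anti-aldol reaction relays all other stereocentres.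

Key step: step 7

Remark: atom numbers C1–C8a are the azulene numbers of the target (C3 carbinol, C3a ring-fusion CH, C4 ester carbon, C6 methyl-bearing alkene carbon, C7 vinyl CH, C8 carbonyl, C8a quaternary carbon).
Assumption: the bromoborane of step 2 is taken as the enantiomer that delivers the (2S,1′S) anti-aldol. This bromoborane and MABR are standard reagents prepared beforehand from commercial materials.

Step 1
Reactants: 1 3-methylbut-3-en-1-ol
Product: 2 3-methylbut-3-enal
Conditions: DMP, NaHCO3, CH2Cl2, 0 °C
Reagents that add atoms: none
Why: Dess–Martin oxidation under bicarbonate buffering should oxidise the primary homoallylic alcohol without moving the 1,1-disubstituted double bond into conjugation; the volatile aldehyde is used at once as a solution.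

Step 2
Reactants: 3 4-methylcyclohex-3-en-1-one; 2 3-methylbut-3-enal
Product: 5 (2S)-2-[(1S)-1-hydroxy-3-methylbut-3-en-1-yl]-4-methylcyclohex-3-en-1-one (anti aldol), via enol borinate 4 (not isolated)
Conditions: trans-2-bromo-4,5-diphenyl-1,3-ditosyl-1,3,2-diazaborolidine (enantiomer that leads to 5), i-Pr2NEt, CH2Cl2, −78 °C; then 2, −78 °C; pH 7 buffer–MeOH
Reagents that add atoms: none
Why: Soft enolisation by the bromoborane at the doubly activated C2 methylene gives the cyclic (E)-enol borinate 4, and a closed Zimmerman–Traxler boron aldol reaction should then give the anti adduct at the α-carbon, the C2-symmetric bis-sulfonamide controller selecting the enolate face and hence both new stereocentres (ring C2 and the carbinol carbon).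

Step 3
Reactants: 5 anti aldol
Product: 6 (1R,2S)-2-[(1S)-1-hydroxy-3-methylbut-3-en-1-yl]-4-methyl-1-(propan-2-yl)cyclohex-3-en-1-ol
Conditions: i-PrMgCl, CeCl3, THF, −78 to 0 °C; aq. NH4Cl
Reagents that add atoms: isopropylmagnesium chloride, CC(C)[Mg]Cl
Why: Organocerium 1,2-addition is barely basic and so should add to the enolisable β,γ-unsaturated aldolate; equatorial attack on the chelated half-chair, anti to the C2 side chain, should place the new tertiary hydroxyl cis to that chain (substrate control by the aldol centre).

Step 4
Reactants: 6 diol; 7 3,4,5-trimethoxybenzoyl chloride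
Product: 8 (1S)-1-[(1S,6R)-6-hydroxy-3-methyl-6-(propan-2-yl)cyclohex-2-en-1-yl]-3-methylbut-3-en-1-yl 3,4,5-trimethoxybenzoate
Conditions: Et3N, DMAP (cat.), CH2Cl2, 0 °C to rt
Reagents that add atoms: none
Why: DMAP-catalysed acylation should take the secondary hydroxyl only, the tertiary one being too hindered.

Step 5
Reactants: 8 hydroxy ester
Product: 9 trimethylsilyl ether of 8 at the tertiary hydroxyl
Conditions: TMSOTf, 2,6-lutidine, CH2Cl2, −78 °C
Reagents that add atoms: trimethylsilyl trifluoromethanesulfonate, C[Si](C)(C)OS(=O)(=O)C(F)(F)F
Why: Silylation with a silyl triflate and lutidine masks the tertiary hydroxyl, which would otherwise direct the peracid to the wrong face and capture the cation of step 7.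

Step 6
Reactants: 9 silyl ether
Product: 10 ring epoxide of 9 with the oxygen cis to isopropyl and trans to the silyloxy group and the side chain
Conditions: mCPBA (1 equiv), NaHCO3, CH2Cl2, −20 to 0 °C
Reagents that add atoms: mCPBA, OOC(=O)c1cccc(Cl)c1
Why: Prilezhaev epoxidation should pick the more nucleophilic trisubstituted ring alkene over the 1,1-disubstituted one and approach from the face opposite to the axial silyloxy group and the allylic side chain, giving the epoxide cis to isopropyl (substrate control).

Step 7
Reactants: 10 epoxide
Product: 13 (3R,3aS,4S,8aS)-3,8-dihydroxy-8a-methyl-6-methylidene-3-(propan-2-yl)decahydroazulen-4-yl 3,4,5-trimethoxybenzoate, via ring-contracted aldehyde 11 (not isolated), via silylated ene adduct 12 (not isolated)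
Conditions: MeAl(OAr)2 (MABR, Ar = 4-bromo-2,6-di-tert-butylphenyl), CH2Cl2, −78 °C; then Me2AlCl, −78 to 0 °C; then 1 M HCl, THF
Reagents that add atoms: none
Why: The aluminium Lewis acid opens the epoxide at its tertiary carbon and the ring bond from the epoxide CH to the side-chain-bearing carbon (future C3a) shifts to that carbon anti to the departing oxygen (Meinwald rearrangement, a pinacol-type ring contraction), giving the α-quaternary cyclopentanecarbaldehyde 11, whose Lewis-acid complex is then attacked by the terminal methallyl carbon in an intramolecular carbonyl-ene reaction that passes an allylic methyl hydrogen to oxygen. Both halves are known reaction types: the Lewis-acid ring contraction of 1-methylcyclohexene oxides to 1-methylcyclopentanecarbaldehydes and the Me2AlCl-promoted ene cyclisation of alkenyl aldehydes whose tether sits on the central ene carbon. The five-membered ring closes by a 1,2-alkyl shift (six-to-five contraction); the seven-membered ring closes through a six-centre ene transition state in which both alkene carbons become ring atoms (endo for the alkene, exo for the carbonyl). C8a is set by stereospecific inversion at the epoxide carbon, so the epoxide face fixed in step 6 puts the formyl group cis to isopropyl and the methyl cis to the silyloxy group; C3a migrates with retention, which fixes the trans ring fusion; the new carbinol centre at C8 is removed in step 8. The step needs the ring-bond shift to beat hydride shift and oxygen capture of the cation, which the tertiary migrating carbon, the bulky phenoxide ligands without nucleophilic counter-ion and the silylated hydroxyl should secure. Bonding at the terminal alkene carbon (Markovnikov sense) is secured by the 1,1-disubstituted alkene, so the seven-membered and not a six-membered ring forms, and any double-bond isomer of the ene product converges in step 8.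

Step 8
Reactants: 13 hydroxy ester with exocyclic methylene
Product: 15 (3R,3aS,4S,8aS)-3-hydroxy-6,8a-dimethyl-8-oxo-3-(propan-2-yl)-1,2,3,3a,4,5,8,8a-octahydroazulen-4-yl 3,4,5-trimethoxybenzoate (target), via β,γ-unsaturated ketone 14 (not isolated)
Conditions: DMP, NaHCO3, CH2Cl2, 0 °C to rt; then DBU (cat.), 0 °C
Reagents that add atoms: none
Why: Dess–Martin oxidation gives the β,γ-unsaturated ketone 14, whose α-methylene (the only enolisable position, C8a being quaternary) is deprotonated by catalytic DBU and reprotonated at the exocyclic carbon, which should move the double bond into conjugation without touching a stereocentre.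

Compound list
1 | 3-methylbut-3-en-1-ol | CC(=C)CCO | starting material
2 | 3-methylbut-3-enal | CC(=C)CC=O | intermediate
3 | 4-methylcyclohex-3-en-1-one | CC1=CCC(=O)CC1 | starting material
4 | trans-2-[(4-methylcyclohexa-1,3-dien-1-yl)oxy]-4,5-diphenyl-1,3-ditosyl-1,3,2-diazaborolidine (enol borinate; one enantiomer, controller stereocentres left unspecified in the SMILES) | CC1=CC=C(OB2N(S(=O)(=O)c3ccc(C)cc3)C(c4ccccc4)C(c5ccccc5)N2S(=O)(=O)c6ccc(C)cc6)CC1 | intermediate
5 | (2S)-2-[(1S)-1-hydroxy-3-methylbut-3-en-1-yl]-4-methylcyclohex-3-en-1-one | O=C1CCC(C)=C[C@H]1[C@@H](O)CC(C)=C | intermediate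
6 | (1R,2S)-2-[(1S)-1-hydroxy-3-methylbut-3-en-1-yl]-4-methyl-1-(propan-2-yl)cyclohex-3-en-1-ol (tertiary OH cis to the side chain) | CC(C)[C@]1(O)CCC(C)=C[C@H]1[C@@H](O)CC(C)=C | intermediate
7 | 3,4,5-trimethoxybenzoyl chloride | COc1cc(C(=O)Cl)cc(OC)c1OC | starting material
8 | (1S)-1-[(1S,6R)-6-hydroxy-3-methyl-6-(propan-2-yl)cyclohex-2-en-1-yl]-3-methylbut-3-en-1-yl 3,4,5-trimethoxybenzoate | CC(C)[C@]1(O)CCC(C)=C[C@H]1[C@@H](OC(=O)c2cc(OC)c(OC)c(OC)c2)CC(C)=C | intermediate
9 | (1S)-1-[(1S,6R)-3-methyl-6-(propan-2-yl)-6-(trimethylsilyloxy)cyclohex-2-en-1-yl]-3-methylbut-3-en-1-yl 3,4,5-trimethoxybenzoate | CC(C)[C@]1(O[Si](C)(C)C)CCC(C)=C[C@H]1[C@@H](OC(=O)c2cc(OC)c(OC)c(OC)c2)CC(C)=C | intermediate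
10 | epoxide of 9 at the ring double bond (7-oxabicyclo[4.1.0]heptane), oxygen cis to isopropyl and trans to the silyloxy group and the side chain | CC(C)[C@]1(O[Si](C)(C)C)CC[C@]2(C)O[C@@H]2[C@H]1[C@@H](OC(=O)c3cc(OC)c(OC)c(OC)c3)CC(C)=C | intermediate
11 | (1S)-1-[(1S,2S,5R)-2-formyl-2-methyl-5-(propan-2-yl)-5-(trimethylsilyloxy)cyclopentyl]-3-methylbut-3-en-1-yl 3,4,5-trimethoxybenzoate | CC(C)[C@]1(O[Si](C)(C)C)CC[C@](C)(C=O)[C@H]1[C@@H](OC(=O)c2cc(OC)c(OC)c(OC)c2)CC(C)=C | intermediate
12 | (3R,3aS,4S,8aS)-8-hydroxy-8a-methyl-6-methylidene-3-(propan-2-yl)-3-(trimethylsilyloxy)decahydroazulen-4-yl 3,4,5-trimethoxybenzoate (C8 configuration not defined) | COc1cc(C(=O)O[C@H]2CC(=C)CC(O)[C@@]3(C)CC[C@@](O[Si](C)(C)C)(C(C)C)[C@H]23)cc(OC)c1OC | intermediate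
13 | (3R,3aS,4S,8aS)-3,8-dihydroxy-8a-methyl-6-methylidene-3-(propan-2-yl)decahydroazulen-4-yl 3,4,5-trimethoxybenzoate (C8 configuration not defined) | COc1cc(C(=O)O[C@H]2CC(=C)CC(O)[C@@]3(C)CC[C@@](O)(C(C)C)[C@H]23)cc(OC)c1OC | intermediate
14 | (3R,3aS,4S,8aS)-3-hydroxy-8a-methyl-6-methylidene-8-oxo-3-(propan-2-yl)decahydroazulen-4-yl 3,4,5-trimethoxybenzoate | COc1cc(C(=O)O[C@H]2CC(=C)CC(=O)[C@@]3(C)CC[C@@](O)(C(C)C)[C@H]23)cc(OC)c1OC | intermediate
15 | (3R,3aS,4S,8aS)-3-hydroxy-6,8a-dimethyl-8-oxo-3-(propan-2-yl)-1,2,3,3a,4,5,8,8a-octahydroazulen-4-yl 3,4,5-trimethoxybenzoate | COc1cc(C(=O)O[C@H]2CC(C)=CC(=O)[C@@]3(C)CC[C@@](O)(C(C)C)[C@H]23)cc(OC)c1OC | target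

Total step count: 8. Longest linear sequence: 8 steps (1 to 15).

Steps most likely to fail

Step 7 (riskiest). After the Lewis acid has opened the epoxide at its tertiary carbon, a hydride shift to the 2-methylcyclohexanone or capture of the cation by the silyloxy oxygen may outrun the ring-bond shift, and the seven-membered ene closure may lag behind. The fallback sets out from 8 and comes back at 13. Hydroxyl-directed epoxidation of 8 (VO(acac)2, t-BuOOH, CH2Cl2) should give the cis-epoxy alcohol F1, with the epoxide on the face opposite to that in 10. Silylation (TMS-imidazole) gives the silyl ether F2. MgBr2·OEt2 then opens the epoxide at the tertiary carbon with inversion to the trans-bromohydrin F3 (as its magnesium alkoxide). In F3 the ring bond antiperiplanar to the equatorial bromide migrates (halohydrin semipinacol ring contraction, a second inversion, with no free cation and no hydride shift), which gives the same aldehyde 11, now isolated. A separate Me2AlCl ene cyclisation (to 12) and acidic desilylation give 13.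

Step 2. Facial discrimination by the boron controller may be weak for this dienol borinate, and the amine may move the β,γ double bonds of ketone or aldehyde into conjugation before the C–C bond forms. The fallback runs from 3 back to 5. Condensation of 3 with (S)-1-amino-2-(methoxymethyl)pyrrolidine gives the SAMP hydrazone F4. Deprotonation (LDA, THF, −78 °C) and addition of 2 give the β-hydroxy hydrazone F5 (azaenolate aldol under auxiliary control). Mild cleavage (aqueous CuCl2 or oxalic acid) returns 5; the enantiomeric auxiliary is taken if the sense of induction demands it.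

Step 6. Discrimination between the two faces of the ring alkene may be poor (the other epoxide would end as the C8a epimer), and some epoxidation of the methallyl alkene may occur. The fallback runs from 9 back to 10 without a new compound (F0). The substrate-controlled peracid is replaced by catalyst-controlled dioxirane transfer (Shi epoxidation: fructose-derived ketone or its enantiomer, Oxone, K2CO3, MeCN–dimethoxymethane–H2O, 0 °C). There the spiro transition state of the chiral dioxirane chooses the face of the trisubstituted alkene, and terminal 1,1-disubstituted alkenes react poorly. Should only the other epoxide be accessible, it is carried through the bromide-mediated double-inversion sequence described for step 7.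

Further compounds
F1 | step 7 | epoxy alcohol from 8, epoxide oxygen cis to the tertiary hydroxyl and the side chain | CC(C)[C@]1(O)CC[C@@]2(C)O[C@H]2[C@H]1[C@@H](OC(=O)c3cc(OC)c(OC)c(OC)c3)CC(C)=C
F2 | step 7 | trimethylsilyl ether of F1 (epoxide epimer of 10) | CC(C)[C@]1(O[Si](C)(C)C)CC[C@@]2(C)O[C@H]2[C@H]1[C@@H](OC(=O)c3cc(OC)c(OC)c(OC)c3)CC(C)=C
F3 | step 7 | trans-bromohydrin from F2, tertiary bromide cis to isopropyl and secondary hydroxyl cis to the silyloxy group | CC(C)[C@]1(O[Si](C)(C)C)CC[C@](C)(Br)[C@@H](O)[C@H]1[C@@H](OC(=O)c2cc(OC)c(OC)c(OC)c2)CC(C)=C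
F4 | step 2 | SAMP hydrazone of 4-methylcyclohex-3-en-1-one | COC[C@@H]1CCCN1N=C2CCC(C)=CC2
F5 | step 2 | SAMP hydrazone of aldol 5 | COC[C@@H]1CCCN1N=C2CCC(C)=C[C@H]2[C@@H](O)CC(C)=C
F0 | step 6 | none | none
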